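**Retrosynthetic overview**
1. Dinklagin A ⇒ cut the C2–aryl bond (this also sets 2S): 6-prenyl-7-silyloxychromone 11 + 6-bromo-2,2-dimethyl-2H-chromene 15, joined by an enantioselective Ni-catalysed reductive conjugate arylation.
2. Chromone 11 ⇒ cut the C6–prenyl bond (Suzuki–Miyaura): 6-bromo-7-hydroxychromone 7 + prenyl-Bpin 9 (from prenyl bromide).
3. 7 ⇒ resorcinol by bromination, Nencki acylation and C1 annulation with trimethyl orthoformate (pyranone ring formed first, on the A-ring branch).
4. 15 ⇒ 4-bromophenol + 3-chloro-3-methylbut-1-yne by propargyl ether formation and Claisen/6π cascade (chromene ring formed on its own branch).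
5. Ring order: chromone pyranone, then (separately) chromene pyran, then the union that turns C2 into the stereocentre.

Assumption: the sense of induction of the new step cannot be known in advance, so the ligand antipode giving 2S is written as (S,S); if the first run shows 2R, the mirror-image ligand is used and nothing else changes.

**Step 1**
Reactants: 1 resorcinol (benzene-1,3-diol)
Product: 2 4-bromobenzene-1,3-diol
Conditions: NBS (1.0 equiv), MeCN, −20 → 0 °C
Reagents that add atoms: N-bromosuccinimide, O=C1CCC(=O)N1Br
Why: Electrophilic aromatic bromination goes to C4 (para to one OH, ortho to the other), and one equivalent at low temperature holds back the 4,6-dibromide.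

**Step 2**
Reactants: 2 4-bromobenzene-1,3-diol; 3 acetic acid
Product: 4 1-(5-bromo-2,4-dihydroxyphenyl)ethan-1-one
Conditions: AcOH (solvent), BF3·OEt2 (3 equiv, promoter), 90 °C; aq. NaOAc work-up
Reagents that add atoms: none
Why: Nencki-type Friedel–Crafts C-acylation can only occur at C6 of 2 (activated by both OH groups and not flanked), and the ortho-hydroxy ketone is held as a boron chelate, so mono-acylation is clean.

**Step 3**
Reactants: 4 1-(5-bromo-2,4-dihydroxyphenyl)ethan-1-one; 5 trimethyl orthoformate
Product: 7 6-bromo-7-hydroxy-4H-chromen-4-one, via 4-methoxychromenylium perchlorate 6 (not isolated)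
Conditions: HC(OMe)3 (6 equiv), 70 % HClO4 (1.2 equiv), 0 °C → rt; then H2O, 80 °C (salt never dried)
Reagents that add atoms: water, O
Why: Acid-promoted condensation of the acetyl CH3 with the orthoformate carbon and ring closure by the 2-OH give the benzopyrylium salt (orthoformate/perchloric acid chromone synthesis), which water hydrolyses to the chromone; free phenols are tolerated and the 7-OH is not alkylated.

**Step 4**
Reactants: 8 prenyl bromide (1-bromo-3-methylbut-2-ene)
Product: 9 4,4,5,5-tetramethyl-2-(3-methylbut-2-en-1-yl)-1,3,2-dioxaborolane (prenyl-Bpin)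
Conditions: B2pin2 (1.05 equiv), Pd2(dba)3 (1 mol %), THF, 60 °C
Reagents that add atoms: bis(pinacolato)diboron, CC1(C)OB(OC1(C)C)B1OC(C)(C)C(C)(C)O1
Why: Pd(0) ionises the allylic bromide to a π-prenyl-palladium, and B–B transmetalation with reductive elimination puts boron on the unsubstituted terminus (Miyaura-type allylic borylation).

**Step 5**
Reactants: 7 6-bromo-7-hydroxy-4H-chromen-4-one; 9 prenyl-Bpin
Product: 10 7-hydroxy-6-(3-methylbut-2-en-1-yl)-4H-chromen-4-one
Conditions: Pd-PEPPSI-IPent (2 mol %), K3PO4 (4 equiv), THF/H2O 5:1, 65 °C; aq. NH4Cl work-up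
Reagents that add atoms: none
Why: Suzuki–Miyaura sp2–sp3 coupling at the only C–Br bond; the bulky NHC–Pd catalyst transfers the prenyl group through its CH2 end (α-selective, no reverse-prenyl isomer), and the substrate reacts as its phenoxide, which shields the pyranone from hydroxide ring opening.

**Step 6**
Reactants: 10 7-hydroxy-6-(3-methylbut-2-en-1-yl)-4H-chromen-4-one
Product: 11 6-(3-methylbut-2-en-1-yl)-7-[(triisopropylsilyl)oxy]-4H-chromen-4-one
Conditions: TIPSCl (1.2 equiv), imidazole (2.5 equiv), DMF, rt
Reagents that add atoms: triisopropylsilyl chloride, CC(C)[Si](Cl)(C(C)C)C(C)C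
Why: Silylation of the only OH removes the acidic phenol before the reductive coupling; TIPS survives Mn/Et3SiCl and later falls to buffered fluoride.

**Step 7**
Reactants: 12 4-bromophenol; 13 3-chloro-3-methylbut-1-yne
Product: 14 1-bromo-4-[(2-methylbut-3-yn-2-yl)oxy]benzene
Conditions: DBU (1.3 equiv), CuCl2·2H2O (0.1 mol %), MeCN, 0 °C → rt
Reagents that add atoms: none
Why: Copper-catalysed propargylic etherification of the tertiary propargylic chloride by the phenoxide gives the aryl 1,1-dimethylpropargyl ether without touching the aryl bromide.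

**Step 8**
Reactants: 14 1-bromo-4-[(2-methylbut-3-yn-2-yl)oxy]benzene
Product: 15 6-bromo-2,2-dimethyl-2H-chromene
Conditions: PhNEt2, 190 °C, 3 h
Reagents that add atoms: none
Why: Aromatic propargyl Claisen rearrangement, enolisation, 1,5-H shift and oxa-6π electrocyclisation close the 2,2-dimethylpyran ring; both ortho positions are equivalent, so Br ends up at C6 (para to O).

**Step 9**
Reactants: 11 6-(3-methylbut-2-en-1-yl)-7-[(triisopropylsilyl)oxy]-4H-chromen-4-one; 15 6-bromo-2,2-dimethyl-2H-chromene (1.3 equiv)
Product: 18 dinklagin A = (2S)-7-hydroxy-2-(2,2-dimethyl-2H-chromen-6-yl)-6-(3-methylbut-2-en-1-yl)-2,3-dihydro-4H-chromen-4-one, via bis-silyl enol ether 16 (not isolated), via TIPS-protected flavanone 17 (not isolated)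
Conditions: NiBr2·glyme (10 mol %), (S,S)-t-Bu-BiOX (12 mol %), Mn powder (3 equiv), Et3SiCl (1.5 equiv), DMA, 10 °C, 24 h; filter through Celite; then TBAF/AcOH (1:1, 4 equiv), THF, 0 °C, 30 min
Reagents that add atoms: none
Why: Proposed new method: an enantioselective, chlorosilane-mediated Ni-catalysed reductive conjugate arylation of a chromone with an aryl bromide, in which L*Ni(0) and Et3SiCl turn 11 into an η3-(4-silyloxychromenyl)nickel species (a nickel-bound 4-silyloxybenzopyrylium), Mn reduces it, 15 adds oxidatively and C2–aryl reductive elimination (C2 is the less hindered allyl terminus, C4 carries OSi and is fully substituted) gives enol silane 16; the C2-symmetric bi(oxazoline) selects which enantiotopic face of the planar benzopyrylium carries nickel (faces exchange by reversible Ni(0) dissociation) and thereby sets C2 as S; the stereocentre is stored as an enol silane that cannot open to the chalcone, and buffered fluoride then cleaves the enol Si–O and aryl Si–O bonds while AcOH protonates C3 without touching C2; the closest known reaction type is the racemic Ni/bipyridine-type reductive conjugate addition of aryl halides to enones with R3SiCl through allylnickel intermediates, together with Ni-catalysed enantioselective arylation of oxocarbenium-type π-allyl species, and what is new is the asymmetric version on a chromone acceptor.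

**Compound list**
1 | resorcinol (benzene-1,3-diol) | Oc1cccc(O)c1 | starting material
2 | 4-bromobenzene-1,3-diol | Oc1ccc(Br)c(O)c1 | intermediate
3 | acetic acid | CC(=O)O | starting material
4 | 1-(5-bromo-2,4-dihydroxyphenyl)ethan-1-one | CC(=O)c1cc(Br)c(O)cc1O | intermediate
5 | trimethyl orthoformate | COC(OC)OC | starting material
6 | 6-bromo-7-hydroxy-4-methoxychromenylium perchlorate (not isolated) | COc1cc[o+]c2cc(O)c(Br)cc12.[O-]Cl(=O)(=O)=O | intermediate
7 | 6-bromo-7-hydroxy-4H-chromen-4-one | O=c1ccoc2cc(O)c(Br)cc12 | intermediate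
8 | prenyl bromide (1-bromo-3-methylbut-2-ene) | CC(C)=CCBr | starting material
9 | 4,4,5,5-tetramethyl-2-(3-methylbut-2-en-1-yl)-1,3,2-dioxaborolane | CC(C)=CCB1OC(C)(C)C(C)(C)O1 | intermediate
10 | 7-hydroxy-6-(3-methylbut-2-en-1-yl)-4H-chromen-4-one | CC(C)=CCc1cc2c(cc1O)occc2=O | intermediate
11 | 6-(3-methylbut-2-en-1-yl)-7-[(triisopropylsilyl)oxy]-4H-chromen-4-one | CC(C)=CCc1cc2c(cc1O[Si](C(C)C)(C(C)C)C(C)C)occc2=O | intermediate
12 | 4-bromophenol | Oc1ccc(Br)cc1 | starting material
13 | 3-chloro-3-methylbut-1-yne | C#CC(C)(C)Cl | starting material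
14 | 1-bromo-4-[(2-methylbut-3-yn-2-yl)oxy]benzene | C#CC(C)(C)Oc1ccc(Br)cc1 | intermediate
15 | 6-bromo-2,2-dimethyl-2H-chromene | CC1(C)C=Cc2cc(Br)ccc2O1 | intermediate
16 | (2S)-2-(2,2-dimethyl-2H-chromen-6-yl)-6-(3-methylbut-2-en-1-yl)-4-[(triethylsilyl)oxy]-7-[(triisopropylsilyl)oxy]-2H-chromene (not isolated) | CC(C)=CCc1cc2c(cc1O[Si](C(C)C)(C(C)C)C(C)C)O[C@H](c1ccc3c(c1)C=CC(C)(C)O3)C=C2O[Si](CC)(CC)CC | intermediate
17 | (2S)-2-(2,2-dimethyl-2H-chromen-6-yl)-6-(3-methylbut-2-en-1-yl)-7-[(triisopropylsilyl)oxy]-2,3-dihydro-4H-chromen-4-one (not isolated) | CC(C)=CCc1cc2c(cc1O[Si](C(C)C)(C(C)C)C(C)C)O[C@H](c1ccc3c(c1)C=CC(C)(C)O3)CC2=O | intermediate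
18 | dinklagin A, (2S)-7-hydroxy-2-(2,2-dimethyl-2H-chromen-6-yl)-6-(3-methylbut-2-en-1-yl)-2,3-dihydro-4H-chromen-4-one | CC(C)=CCc1cc2c(cc1O)O[C@H](c1ccc3c(c1)C=CC(C)(C)O3)CC2=O | target

**Step count and risks**
Total steps: 9. Longest linear sequence: 6 (steps 1, 2, 3, 5, 6, 9). The side branches are step 4 (joins at step 5) and steps 7–8 (join at step 9).

The three steps most likely to fail:

Step 9, the new coupling, may give low ee, biaryl from 15 or simple reduction of the chromone. The known replacement sets out from 15. Bromine–lithium exchange (n-BuLi, THF, −78 °C), B(OiPr)3 and dilute HCl give (2,2-dimethyl-2H-chromen-6-yl)boronic acid F1. F1 is added to chromone 11 by the established Rh(I)/chiral-diene asymmetric 1,4-addition of arylboronic acids to chromones ([RhCl(C2H4)2]2, chiral bicyclo[2.2.2]octadiene ligand of the antipode that gives 2S, aq. KOH 0.3 equiv, dioxane, 40 °C). This gives 17, here isolated, so the fallback comes back to the route at 17, which TBAF/AcOH converts to 18 exactly as in the second half of step 9. The same material serves as the reference for assigning the sense of induction of the new step.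

Step 5 may give the reverse-prenyl (γ) isomer or stall on the electron-rich bromophenoxide. The fallback reverses the polarity of the partners and sets out from 7. TIPSCl/imidazole gives 6-bromo-7-[(triisopropylsilyl)oxy]-4H-chromen-4-one F2, and Miyaura borylation (B2pin2, Pd(dppf)Cl2, KOAc, dioxane, 90 °C) gives 6-(4,4,5,5-tetramethyl-1,3,2-dioxaborolan-2-yl)-7-[(triisopropylsilyl)oxy]-4H-chromen-4-one F3. Pd(PPh3)4/K2CO3 (THF/H2O, 50 °C) then couples F3 with prenyl bromide 8 through a π-prenyl-palladium that is arylated at its CH2 end. This comes back to the route at 11, and steps 4 and 6 fall away.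

Step 1 may over-brominate the very electron-rich ring or give some 2-bromo isomer. The fallback changes the order of events and sets out from 1. Nencki acylation with 3 (ZnCl2, AcOH, 140 °C) gives 1-(2,4-dihydroxyphenyl)ethan-1-one F4, whose deactivated ring takes one bromine cleanly (NBS, MeCN, 0 °C) para to the chelated 2-OH; any 3-bromo isomer is removed by crystallisation. This comes back to the route at 4, and step 2 falls away.

**Further compounds**
F1 | step 9 | (2,2-dimethyl-2H-chromen-6-yl)boronic acid | CC1(C)C=Cc2cc(B(O)O)ccc2O1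
F2 | step 5 | 6-bromo-7-[(triisopropylsilyl)oxy]-4H-chromen-4-one | O=c1ccoc2cc(O[Si](C(C)C)(C(C)C)C(C)C)c(Br)cc12
F3 | step 5 | 6-(4,4,5,5-tetramethyl-1,3,2-dioxaborolan-2-yl)-7-[(triisopropylsilyl)oxy]-4H-chromen-4-one | O=c1ccoc2cc(O[Si](C(C)C)(C(C)C)C(C)C)c(B3OC(C)(C)C(C)(C)O3)cc12
F4 | step 1 | 1-(2,4-dihydroxyphenyl)ethan-1-one | CC(=O)c1ccc(O)cc1O
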